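## The problem

The target is a flavone: a 4H-chromen-4-one (ring A fused to the pyranone ring C) with a 2,4-dihydroxyphenyl group (ring B) at C2, a prenyl group at C3, a free hydroxyl at C5 and a methyl ether at C7. It has no stereocentre and no stereogenic double bond, so the difficulties are regiochemical and chemoselective only. The hard bond is C3–C1''. C3 is fully substituted and sits between the C4 carbonyl and the ortho-substituted ring B, and direct electrophilic prenylation of a 5,7-dioxygenated flavone would go to C6, C8 or oxygen instead. The two oxygens of ring A must end differently (C5–OH, C7–OMe) and ring B must end as a free resorcinol, which sets the protecting-group problem. The prenyl double bond is the fragile group: it excludes hydrogenolysis, and strong acid can hydrate it, add HCl to it or close it onto a nearby oxygen. C2 of the pyranone is open to hydroxide and the two electron-rich rings to electrophiles. The enabling feature is that C3 is the α-carbon of an aryl ynone C4(=O)–C3≡C2–ring B. When an ortho-methoxy oxygen of ring A closes the O1–C2 bond under an iodine electrophile, iodine is delivered to C3 and nowhere else, and the resulting C3–I bond is a good partner for zerovalent palladium.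

## Retrosynthesis

Target 11 is first traced back to its fully protected form 10, in which ring B carries two benzyl ethers and C5 a methyl ether. The bonds cut are two O–benzyl bonds and the C5 O–methyl bond. Benzyl is chosen because it survives organolithium, iodonium and aqueous phosphate, and because the boron trihalide that cleaves the chelated C5 methyl ether also cleaves benzyl ethers. The C7 methyl ether has no carbonyl to chelate and should stay. Hydrogenolysis is excluded by the prenyl group, so the forward reaction must be a Lewis-acid cleavage cold enough to spare the olefin.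

Compound 10 is cut at C3–C1'' into the 3-iodoflavone 8 and prenylboronic acid pinacol ester 9. This cut is preferred to enolate or Friedel–Crafts prenylation because it addresses C3 through a pre-placed halogen and not through the intrinsic nucleophilicity of the flavone, which favours ring A. The precursor 8 has no olefin and no regiochemical ambiguity. The forward reaction must couple at the primary terminus of the prenyl unit and must outrun protodeiodination at a hindered vinyl position.

Iodide 8 is cut at O1–C2 and C3–I to the ynone 7. The alternative, iodination of a preformed flavone, would have to distinguish C3 from C6 and C8. In the ynone closure the iodine arrives at C3 as part of ring formation, and because ring A of 7 is a symmetric 2,4,6-trimethoxyphenyl group either ortho oxygen gives the same chromone. The forward reaction needs an iodine electrophile whose counter-ion removes the methyl group from the cyclic oxonium ion.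

Ynone 7 is cut at the C4–C3 bond to the lithium acetylide 5, generated from alkyne 3, and 2,4,6-trimethoxybenzaldehyde 4, with the carbinol 6 as the oxidation-level intermediate. Direct acylation of the alkyne with a hindered, electron-rich aroyl chloride is less certain than addition to the aldehyde followed by a neutral oxidation. The carbinol 6 is racemic, which does not matter because its stereocentre disappears in 7.

Alkyne 3 comes from aldehyde 2 by one-carbon homologation, and 2 from 2,4-dihydroxybenzaldehyde 1 by double O-benzylation. Both are routine operations on a commercial resorcinol aldehyde, and 4 and 9 are purchased.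

## Roads not taken

Alternative 1: The cut removes O1–C2 and C3–C1'' together and leads back to ynone A1, whose ring A carries two equivalent prenyl ethers and whose ring B carries methoxymethyl ethers. In the forward step Pd(PPh3)4, a zerovalent palladium complex, would ionise one aryl prenyl ether; the phenoxide would add to the ynone to close ring C and the C3 allenolate would capture the prenylpalladium cation to give A2.
- Merits: ring C and the C3–C1'' bond form in one operation, no iodine or boron reagent is needed, the surviving C5 prenyl ether and the methoxymethyl ethers can be removed without a strong Lewis acid, and the sequence is at least one step shorter than the chosen one. In step economy and in the mildness of its end game it is the better plan.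
- Weak points: the prenylpalladium cation can be captured at either allyl terminus and at oxygen or carbon, or by the phenoxide again. Protonation of the cyclised anion gives a flavone with hydrogen at C3. No tuned ligand controls the recombination. The ring A building block with two prenyl ethers and one methyl ether is not commercial and needs a selective methylation.
- Comparison: the chosen plan separates the two events. Iodine is placed at C3 by a mechanistically fixed cyclisation, and the allyl regiochemistry is handed to a ligand-controlled coupling that can be optimised alone.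

Alternative 2: The cut is C2–C1'. The 2-methylsulfanyl-3-prenylchromone A3 and the ring B boronic acid A4 would couple under Pd(PPh3)4 (zerovalent palladium) and stoichiometric Cu(O2CC4H3S), the thiophene-2-carboxylate of monovalent copper, to give A5.
- Merits: the route is convergent, ring B enters last and could be varied, the base-free coupling tolerates the free C5 hydroxyl, and the methoxymethyl ethers of A5 fall to dilute acid. In convergence and in the final deprotection it is better than the chosen plan.
- Weak points: the new bond is a doubly hindered biaryl-type link between C2, next to the C3 prenyl group, and an ortho-alkoxy boronic acid that is prone to protodeboronation. The chelating 5-hydroxy-4-keto unit can bind the copper, which is already needed in full equivalents. The prenyl group must be placed at C3 of A3 by an alkylation in which carbon, oxygen and sulfur compete.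
- Comparison: the chosen plan builds the C2–ring B bond from an aldehyde and an acetylide, and its only palladium step joins a primary allyl carbon.

Alternative 3: The cut is O1–C8a. The enol oxygen on the ring B carbonyl of the 2-bromoaryl diketone A6 would displace bromide under CuI (monovalent copper) and carbonate to give A7.
- Merits: the prenyl group is introduced by C-alkylation of a 1,3-diketone with prenyl bromide, which is linear by its mechanism, so this route is more secure than the chosen one on prenyl regiochemistry. It uses no palladium.
- Weak points: ring A must be desymmetrised as a 2-bromo-4,6-dimethoxyaryl ketone, which costs steps and has its own regiochemical problem. The 2-alkyl-1,3-diaryl diketone is crowded and liable to retro-Claisen cleavage under hot carbonate. The end game still needs a Lewis-acid cleavage of the C5 methyl ether with the prenyl group present, so nothing is gained there.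
- Comparison: the chosen plan starts ring A from a symmetric commercial aldehyde, closes ring C at −78 °C, and accepts in exchange the need to control the allyl terminus in the coupling.

Key step: step 6

Remark on the chemistry: the target has no stereogenic element; carbinol 6 is made as the racemate and its stereocentre is removed in step 4.

## Route

Step 1
Reactants: 1 2,4-dihydroxybenzaldehyde
Product: 2 2,4-bis(benzyloxy)benzaldehyde
Conditions: BnBr (2.5 equiv), K2CO3, DMF, 60 °C
Reagents that add atoms: benzyl bromide, BrCc1ccccc1
Why: Williamson etherification; carbonate in DMF alkylates both phenols, the chelated 2-hydroxyl needing the excess of bromide and gentle heat, and the aldehyde is inert.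

Step 2
Reactants: 2 2,4-bis(benzyloxy)benzaldehyde
Product: 3 2,4-bis(benzyloxy)-1-ethynylbenzene
Conditions: dimethyl (1-diazo-2-oxopropyl)phosphonate, K2CO3, MeOH/THF, 0 °C → rt
Reagents that add atoms: dimethyl (1-diazo-2-oxopropyl)phosphonate, COP(=O)(OC)C(=[N+]=[N-])C(C)=O
Why: Seyferth–Gilbert homologation in the Ohira–Bestmann variant: methanolysis of the reagent gives the diazomethylphosphonate anion, which olefinates the aldehyde and loses N2 with a 1,2-shift to the terminal alkyne. The carbonate conditions leave the benzyl ethers untouched; the electron-rich aldehyde may need a longer reaction time.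

Step 3
Reactants: 3 2,4-bis(benzyloxy)-1-ethynylbenzene; 4 2,4,6-trimethoxybenzaldehyde
Product: 6 3-[2,4-bis(benzyloxy)phenyl]-1-(2,4,6-trimethoxyphenyl)prop-2-yn-1-ol (racemic), via lithium arylacetylide 5 (not isolated)
Conditions: n-BuLi, THF, −78 °C; then 4, −78 → 0 °C; NH4Cl (aq)
Reagents that add atoms: none
Why: Deprotonation of the terminal alkyne and 1,2-addition of the lithium acetylide to a non-enolisable aldehyde. The carbinol forms as a racemate, which is irrelevant because step 4 removes the stereocentre; it is worked up under neutral conditions because it ionises easily.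

Step 4
Reactants: 6 3-[2,4-bis(benzyloxy)phenyl]-1-(2,4,6-trimethoxyphenyl)prop-2-yn-1-ol
Product: 7 3-[2,4-bis(benzyloxy)phenyl]-1-(2,4,6-trimethoxyphenyl)prop-2-yn-1-one
Conditions: MnO2 (excess), CH2Cl2, rt
Reagents that add atoms: none
Why: MnO2 oxidation of a doubly activated (benzylic and propargylic) alcohol to the ynone under neutral, non-aqueous conditions, which avoids acid-promoted ionisation or Meyer–Schuster rearrangement of 6.

Step 5
Reactants: 7 3-[2,4-bis(benzyloxy)phenyl]-1-(2,4,6-trimethoxyphenyl)prop-2-yn-1-one
Product: 8 2-[2,4-bis(benzyloxy)phenyl]-3-iodo-5,7-dimethoxy-4H-chromen-4-one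
Conditions: ICl (1.1 equiv), CH2Cl2, −78 °C; then Na2S2O3 (aq)
Reagents that add atoms: iodine monochloride, ClI
Why: Iodine monochloride-induced 6-endo-dig iodocyclisation of an ortho-methoxyaryl ynone: a methoxy oxygen of ring A opens the iodonium ion at the alkyne carbon attached to ring B, where positive charge is stabilised by the dialkoxyaryl group and is remote from the carbonyl, and chloride demethylates the oxonium ion to release chloromethane. The two ortho-methoxy groups are equivalent, so only one chromone can form and iodine ends at C3; low temperature and near-stoichiometric ICl are meant to keep the electron-rich rings from being iodinated.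

Step 6
Reactants: 8 2-[2,4-bis(benzyloxy)phenyl]-3-iodo-5,7-dimethoxy-4H-chromen-4-one; 9 prenylboronic acid pinacol ester (4,4,5,5-tetramethyl-2-(3-methylbut-2-en-1-yl)-1,3,2-dioxaborolane)
Product: 10 2-[2,4-bis(benzyloxy)phenyl]-5,7-dimethoxy-3-(3-methylbut-2-en-1-yl)-4H-chromen-4-one
Conditions: Pd(OAc)2 (5 mol %), 2-di-tert-butylphosphino-2',4',6'-triisopropylbiphenyl (t-BuXPhos, 10 mol %), K3PO4 (aq), THF, 40 °C
Reagents that add atoms: none
Why: Zerovalent palladium formed in the flask from Pd(OAc)2 and the phosphine inserts into the C3–I bond of 8, a vinyl iodide activated by the C4 carbonyl. The phosphate-activated boronate 9 transmetalates to a prenylpalladium species whose σ forms at C1'' and C3'' interconvert through the π-allyl complex. The bulky di-tert-butylbiarylphosphine disfavours palladium at the tertiary carbon and promotes reductive elimination from the primary σ-allyl form, which gives the linear prenyl group and not the 1,1-dimethylallyl isomer. The closest known reaction type is the ligand-controlled α-selective Suzuki–Miyaura coupling of 3,3-disubstituted allylboronates with aryl and vinyl halides. No ring is closed and no stereocentre is created. Site selectivity needs no further control, because the iodine was placed at C3 by the cyclisation of step 5, so C6 and C8 of ring A and all of ring B stay untouched. The benzyl and methyl ethers are inert to the mild aqueous base, and the low temperature limits protodeiodination and migration of the prenyl double bond.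

Step 7
Reactants: 10 2-[2,4-bis(benzyloxy)phenyl]-5,7-dimethoxy-3-(3-methylbut-2-en-1-yl)-4H-chromen-4-one
Product: 11 2-(2,4-dihydroxyphenyl)-5-hydroxy-7-methoxy-3-(3-methylbut-2-en-1-yl)-4H-chromen-4-one
Conditions: BCl3 (6 equiv), C6HMe5 (6 equiv), CH2Cl2, −78 → 0 °C; MeOH, then NaHCO3 (aq)
Reagents that add atoms: none
Why: Lewis-acid ether cleavage: BCl3 removes the aryl benzyl ethers at −78 °C while pentamethylbenzene traps the benzyl cations by Friedel–Crafts alkylation, and on warming it cleaves the C5 methyl ether through the six-membered boron chelate with the C4 carbonyl, leaving the unchelated C7 methyl ether. The scavenger and the low temperature are meant to keep cations and HCl away from the prenyl double bond.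

## Compound list

1 | 2,4-dihydroxybenzaldehyde | O=Cc1ccc(O)cc1O | starting material
2 | 2,4-bis(benzyloxy)benzaldehyde | O=Cc1ccc(OCc2ccccc2)cc1OCc1ccccc1 | intermediate
3 | 2,4-bis(benzyloxy)-1-ethynylbenzene | C#Cc1ccc(OCc2ccccc2)cc1OCc1ccccc1 | intermediate
4 | 2,4,6-trimethoxybenzaldehyde | COc1cc(OC)c(C=O)c(OC)c1 | starting material
5 | lithium [2,4-bis(benzyloxy)phenyl]acetylide (not isolated) | [Li]C#Cc1ccc(OCc2ccccc2)cc1OCc1ccccc1 | intermediate
6 | 3-[2,4-bis(benzyloxy)phenyl]-1-(2,4,6-trimethoxyphenyl)prop-2-yn-1-ol (racemic) | COc1cc(OC)c(C(O)C#Cc2ccc(OCc3ccccc3)cc2OCc2ccccc2)c(OC)c1 | intermediate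
7 | 3-[2,4-bis(benzyloxy)phenyl]-1-(2,4,6-trimethoxyphenyl)prop-2-yn-1-one | COc1cc(OC)c(C(=O)C#Cc2ccc(OCc3ccccc3)cc2OCc2ccccc2)c(OC)c1 | intermediate
8 | 2-[2,4-bis(benzyloxy)phenyl]-3-iodo-5,7-dimethoxy-4H-chromen-4-one | COc1cc(OC)c2c(=O)c(I)c(-c3ccc(OCc4ccccc4)cc3OCc3ccccc3)oc2c1 | intermediate
9 | prenylboronic acid pinacol ester | CC(C)=CCB1OC(C)(C)C(C)(C)O1 | starting material
10 | 2-[2,4-bis(benzyloxy)phenyl]-5,7-dimethoxy-3-(3-methylbut-2-en-1-yl)-4H-chromen-4-one | COc1cc(OC)c2c(=O)c(CC=C(C)C)c(-c3ccc(OCc4ccccc4)cc3OCc3ccccc3)oc2c1 | intermediate
11 | 2-(2,4-dihydroxyphenyl)-5-hydroxy-7-methoxy-3-(3-methylbut-2-en-1-yl)-4H-chromen-4-one | COc1cc(O)c2c(=O)c(CC=C(C)C)c(-c3ccc(O)cc3O)oc2c1 | target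

## Step count and risks

Total step count: 7. Longest linear sequence: 7 steps (1 → 11); 4 and 9 enter as purchased compounds.

Step 6 (key step). The most likely failures are reductive elimination at the tertiary allyl terminus, which would give the 1,1-dimethylallyl isomer, and protodeiodination, because transmetalation at the crowded C3 (between the C4 carbonyl and the ortho-benzyloxy ring B) may be slow. The fallback sets out from 8. A Suzuki–Miyaura coupling with allylboronic acid pinacol ester, whose two allyl termini are equivalent, should give 3-allyl-2-[2,4-bis(benzyloxy)phenyl]-5,7-dimethoxy-4H-chromen-4-one F1. Cross-metathesis of F1 with an excess of 2-methyl-2-butene under the second-generation Grubbs catalyst would then convert the allyl into the prenyl group, returning to the route at 10.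

Step 5. Two things may go wrong. The electron-rich rings A and B may be iodinated in competition with the alkyne, and the ortho-benzyloxy oxygen of ring B may close onto the carbonyl-side alkyne carbon (5-endo) instead of the ring A methoxy oxygen closing 6-endo. The fallback sets out from 2 and avoids the ynone. Claisen–Schmidt condensation of 2 with purchased 1-(2-hydroxy-4,6-dimethoxyphenyl)ethanone (KOH, EtOH) should give (E)-3-[2,4-bis(benzyloxy)phenyl]-1-(2-hydroxy-4,6-dimethoxyphenyl)prop-2-en-1-one F2. Oxidative cyclisation with catalytic I2 in hot DMSO should give 2-[2,4-bis(benzyloxy)phenyl]-5,7-dimethoxy-4H-chromen-4-one F3. Deprotonation of F3 at C3 with LiN(iPr)2 at −78 °C and quenching with I2 places the iodine by directed metalation, not by electrophilic substitution, and returns to the route at 8.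

Step 7. The prenyl double bond may add HCl or be attacked by benzyl cations, and the chelation-assisted demethylation may be incomplete at a temperature the olefin tolerates. The fallback moves the Lewis-acid step ahead of the prenylation and sets out from 8. BCl3 with pentamethylbenzene should give 2-(2,4-dihydroxyphenyl)-5-hydroxy-3-iodo-7-methoxy-4H-chromen-4-one F4. Acetylation (Ac2O, pyridine, DMAP) gives the triacetate 4-(5-acetoxy-3-iodo-7-methoxy-4-oxo-4H-chromen-2-yl)-1,3-phenylene diacetate F5. The coupling of step 6 with 9 gives the 3-prenyl triacetate 4-[5-acetoxy-7-methoxy-3-(3-methylbut-2-en-1-yl)-4-oxo-4H-chromen-2-yl]-1,3-phenylene diacetate F6; partial acetate loss in the aqueous phosphate is harmless. K2CO3 in MeOH at room temperature then removes the acetates without any acid and returns to the route at 11.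

Step 3 (with step 4). The carbinol 6 is both 2,4,6-trimethoxybenzylic and propargylic and may ionise on silica gel or during oxidation, leading to ether formation or Meyer–Schuster rearrangement. The fallback sets out from 5, generated from 3 as in step 3, and skips the carbinol. Acylation of 5 with N,2,4,6-tetramethoxy-N-methylbenzamide F7, prepared from purchased 2,4,6-trimethoxybenzoic acid with 1,1'-carbonyldiimidazole and N,O-dimethylhydroxylamine hydrochloride, should give the ynone directly after collapse of the chelated tetrahedral intermediate on work-up, returning to the route at 7.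

## Further compounds

F1 | step 6 | 3-allyl-2-[2,4-bis(benzyloxy)phenyl]-5,7-dimethoxy-4H-chromen-4-one | COc1cc(OC)c2c(=O)c(CC=C)c(-c3ccc(OCc4ccccc4)cc3OCc3ccccc3)oc2c1
F2 | step 5 | (E)-3-[2,4-bis(benzyloxy)phenyl]-1-(2-hydroxy-4,6-dimethoxyphenyl)prop-2-en-1-one | COc1cc(O)c(C(=O)/C=C/c2ccc(OCc3ccccc3)cc2OCc2ccccc2)c(OC)c1
F3 | step 5 | 2-[2,4-bis(benzyloxy)phenyl]-5,7-dimethoxy-4H-chromen-4-one | COc1cc(OC)c2c(=O)cc(-c3ccc(OCc4ccccc4)cc3OCc3ccccc3)oc2c1
F4 | step 7 | 2-(2,4-dihydroxyphenyl)-5-hydroxy-3-iodo-7-methoxy-4H-chromen-4-one | COc1cc(O)c2c(=O)c(I)c(-c3ccc(O)cc3O)oc2c1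
F5 | step 7 | 4-(5-acetoxy-3-iodo-7-methoxy-4-oxo-4H-chromen-2-yl)-1,3-phenylene diacetate | COc1cc(OC(C)=O)c2c(=O)c(I)c(-c3ccc(OC(C)=O)cc3OC(C)=O)oc2c1
F6 | step 7 | 4-[5-acetoxy-7-methoxy-3-(3-methylbut-2-en-1-yl)-4-oxo-4H-chromen-2-yl]-1,3-phenylene diacetate | COc1cc(OC(C)=O)c2c(=O)c(CC=C(C)C)c(-c3ccc(OC(C)=O)cc3OC(C)=O)oc2c1
F7 | step 3 | N,2,4,6-tetramethoxy-N-methylbenzamide | COc1cc(OC)c(C(=O)N(C)OC)c(OC)c1
A1 | alternative 1 | 3-[2,4-bis(methoxymethoxy)phenyl]-1-[4-methoxy-2,6-bis(3-methylbut-2-en-1-yloxy)phenyl]prop-2-yn-1-one | COc1cc(OCC=C(C)C)c(C(=O)C#Cc2ccc(OCOC)cc2OCOC)c(OCC=C(C)C)c1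
A2 | alternative 1 | 2-[2,4-bis(methoxymethoxy)phenyl]-7-methoxy-3-(3-methylbut-2-en-1-yl)-5-(3-methylbut-2-en-1-yloxy)-4H-chromen-4-one | COc1cc(OCC=C(C)C)c2c(=O)c(CC=C(C)C)c(-c3ccc(OCOC)cc3OCOC)oc2c1
A3 | alternative 2 | 5-hydroxy-7-methoxy-2-(methylsulfanyl)-3-(3-methylbut-2-en-1-yl)-4H-chromen-4-one | COc1cc(O)c2c(=O)c(CC=C(C)C)c(SC)oc2c1
A4 | alternative 2 | [2,4-bis(methoxymethoxy)phenyl]boronic acid | COCOc1ccc(B(O)O)c(OCOC)c1
A5 | alternative 2 | 2-[2,4-bis(methoxymethoxy)phenyl]-5-hydroxy-7-methoxy-3-(3-methylbut-2-en-1-yl)-4H-chromen-4-one | COc1cc(O)c2c(=O)c(CC=C(C)C)c(-c3ccc(OCOC)cc3OCOC)oc2c1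
A6 | alternative 3 | 1-[2,4-bis(methoxymethoxy)phenyl]-3-(2-bromo-4,6-dimethoxyphenyl)-2-(3-methylbut-2-en-1-yl)propane-1,3-dione | COc1cc(Br)c(C(=O)C(CC=C(C)C)C(=O)c2ccc(OCOC)cc2OCOC)c(OC)c1
A7 | alternative 3 | 2-[2,4-bis(methoxymethoxy)phenyl]-5,7-dimethoxy-3-(3-methylbut-2-en-1-yl)-4H-chromen-4-one | COc1cc(OC)c2c(=O)c(CC=C(C)C)c(-c3ccc(OCOC)cc3OCOC)oc2c1
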